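A small charge of precatalyst, 10 mol%, gives a single-handed free catalyst, and what I follow is the small excess that catalyst leaves in a racemate.

| flask | left-handed substrate | right-handed substrate | solid reagent | precatalyst | remark | time |
|---|---|---|---|---|---|---|
| red | 0.23 M | 0.23 M | 1 equiv | 10 mol% | run made earlier |  |
| violet | 0.51 M | 0.51 M | 1 equiv | 10 mol% | run made earlier |  |
| north-east | 0.34 M | 0.34 M | 1.00 equiv | 10 mol% |  | 25 min |
| south | 0.34 M | 0.34 M | 1.00 equiv | 10 mol% |  | 8.0 min |

| run | time / min | right-handed substrate / % | left-handed substrate / % |
|---|---|---|---|
| red | 2.00 | 50.1 | 49.4 |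
| red | 5.00 | 49.9 | 49.0 |
| red | 10.0 | 48.9 | 47.9 |
| red | 15.0 | 48.5 | 45.3 |
| violet | 1.33 | 50.3 | 50.4 |
| violet | 3.00 | 49.7 | 50.6 |
| violet | 6.00 | 49.4 | 49.0 |
| violet | 15.0 | 47.8 | 44.3 |

(readings scatter by 0.3 percentage points)

- which of the two ends with the higher excess of right-handed substrate over left-handed substrate among what is left of the two ("neither" if they lie within 2 percentage points) (north-east / south / neither)
- excess of right-handed substrate over left-handed substrate among what is left of the two at the end, north-east
- excess of right-handed substrate over left-handed substrate among what is left of the two at the end, south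

- free catalyst is single-handed; left-handed substrate and right-handed substrate are mirror images of each other, charged as a racemate, each of them at the stated concentration
- solid reagent is a solid; its amount is given per volume of the solution
- what was read earlier has a scatter of 0.3 percentage points, one standard deviation
- at the start none of the solid reagent is in solution
- an excess is below zero if the other one leads

At 15.0 min the red run has lost 6.20 % of the two substrates and shows an excess of 3.41 %, while the violet run has lost 7.90 % and shows 3.80 %. Dividing gives 0.550 and 0.481, so I carry their mean, g = 0.516, the excess won per unit of substrate lost.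

The red run's loss goes from 3.20 % at 10.0 min to 6.20 % at 15.0 min, close to the square of the time. I take the mean loss at 15.0 min, 7.05 %, for 0.34 M as well. My reckoning is then g times that loss times the squared time ratio: 10.1 % for north-east and 1.03 % for south.

Is one number enough? In the red run at 10.0 min, g predicts 1.65 % and the readings give 1.03 %, a gap not far beyond a scatter of 0.3 percentage points on each reading. But 25 min lies beyond the last reading.

The forecast gives 10.5 % for north-east, slightly above my figure, and 1 % for south: “North-east clearly ends higher.”

    free catalyst + right-handed substrate ⇌ catalyst intermediate B (K = 0.730 M⁻¹, k = 73.0 M⁻¹ min⁻¹)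
    partner + catalyst intermediate A → free catalyst + left-handed product (k = 4.80 M⁻¹ min⁻¹)
    free catalyst + left-handed substrate ⇌ catalyst intermediate A (K = 1.90 M⁻¹, k = 1200 M⁻¹ min⁻¹)
    solid reagent ⇌ partner, rate k4*(cs4 - [partner]) while solid is left; crystals form when [partner] > cs4 (solubility = 0.260 M, k = 0.0740 min⁻¹)
    partner + precatalyst → free catalyst + spent reagent (k = 1.30 M⁻¹ min⁻¹)
    left-handed substrate ⇌ right-handed substrate (k = 0.0530 min⁻¹)
    partner + catalyst intermediate B → free catalyst + right-handed product (k = 1.70 M⁻¹ min⁻¹)

The flask gives 7.23 % for north-east and 1.00 % for south, so north-east leads. In north-east the relaxation half-life of the two substrates by their interconversion, 6.54 min, is short against 25 min. There g times the loss of 18.2 % gives 9.39 %, above the excess found. Read at 1.5 h, the same flask has lost 45.1 %, g gives 23.3 %, and the excess found is 1.47 %, within the margin of 2 points from south's 1.00 %.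

The data are simulated with made-up constants; noise was put on by code.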